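How much of Q has reacted after 3.0 d at each charge of E, and does raising E move that by more than the margin?

common to all: Q 0.072 M
- grey: E 0.74 equiv; L 0.036 M; run made earlier
- teal: E 2 equiv; L 0.036 M; run made earlier
- delta: E 1.00 equiv; L 0.0360 M; time 3.0 d
- alpha: E 1.30 equiv; L 0.0360 M; time 3.0 d
- zeta: E 1.70 equiv; L 0.0360 M; time 3.0 d

| run | time / h | Q / % | G / % |
|---|---|---|---|
| grey | 8.00 | 54.1 | 11.5 |
| grey | 15.0 | 40.6 | 15.4 |
| grey | 20.0 | 34.4 | 18.9 |
| grey | 30.0 | 29.2 | 22.2 |
| grey | 40.0 | 24.7 | 23.6 |
| teal | 3.00 | 64.7 | 13.9 |
| teal | 10.0 | 34.4 | 29.1 |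
| teal | 15.0 | 23.2 | 36.1 |
| teal | 25.0 | 13.6 | 43.1 |
| teal | 40.0 | 6.3 | 48.0 |

(standard deviation of a reading: 0.5 percentage points)

* part of the Q that has reacted at the end, delta
* part of the Q that has reacted at the end, alpha
* part of the Q that has reacted at the end, zeta
* what raising the equivalents of E from its lowest to its highest value here does to the part of the Q that has reacted (changes below 5 percentage points count as none) (no change / it falls / it rises)

- what was read earlier has a scatter of 0.5 percentage points, one standard deviation

L is charged at half the amount of Q. In the readings at 40.0 h, the part of Q lost without appearing as G is 51.7% in grey and 45.7% in teal, close to that charge. So I read L as a second partner for Q, taken one to one, and as the limiting reagent of that route. That leaves a share s = 50.0% of Q for E to turn over.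

On that share I count turnovers n, where n = ln(s/Q) and Q is the fraction of the charge still there. If I treat the fall as pseudo-first-order in Q, with E held at its charge of e equivalents, the count grows with e and with the time t:

n = κ · e · t, and Q left = s · exp(−n)

Grey's last reading gives n = ln(s/Q) = 0.705, so κ is 0.0238 h⁻¹. Teal's gives 2.07, so κ is 0.0259 h⁻¹. I take the mean, 0.0249 h⁻¹, and call it the turnover rate: turnovers per equivalent of E per unit time. My reckoning for the time asked is then:

delta: n = 1.79, Q left 8.35%, reacted 91.6%

alpha: n = 2.33, Q left 4.88%, reacted 95.1%

zeta: n = 3.04, Q left 2.39%, reacted 97.6%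

That is a rise of 6 percentage points, above the margin. But n counts the E charged, not the E still free, and the runs stop at 40.0 h, short of 3.0 d, so I expect Q to stand higher than these values, and late Q in delta is the reading to watch.

The forecast gives 90.5%, 94.5% and 97.4%, slightly below mine, with the trend it rises. Its ground for the late stretch is that “Q decays by about k·E alone”.

The flask gives 87.1%, 92.5% and 96.7% for delta, alpha and zeta: it rises, by 9.5 points, and the forecast is right within its tolerance.

    Q + L → J (k = 3.00 M⁻¹ h⁻¹)
    E + Z ⇌ D, settled at all times (K = 12000 M⁻¹)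
    Q + E → Z + G (k = 0.440 M⁻¹ h⁻¹)
    2 Q → X (k = 0.0170 M⁻¹ h⁻¹)

Delta's count comes to 1.36, below my 1.79, and 28.3% of its E is still free at the end. For the neighbour of alpha charged with 0.330 equiv of E, the turnover rate 0.0249 h⁻¹ counts 0.591 turnovers and leaves Q at 27.7%; that flask holds 32.4%.

The readings stem from a simulated flask for an exercise, and the scatter is random.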